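**Retrosynthetic overview**
1. Target ⇒ O‑protected 6‑alkyl‑luteolin. The last two operations are tertiary‑acetate cleavage and global hydrogenolysis of four benzyl ethers, so no acid is used late in the route.
2. C6(aryl)–CH2 bond ⇒ Negishi sp2–sp3 coupling of 6‑iodo‑tetra‑O‑benzyl‑luteolin with a (2‑acetoxy‑2,6,6‑trimethylcyclohexyl)methylzinc iodide.
3. Zinc reagent ⇒ primary iodide ⇒ (iododecarboxylation, Pinnick, ozonolysis) trans‑fused bicyclic enol ether. The ozonolysis leaves the tertiary alcohol already masked as its acetate.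
4. Enol ether ⇒ achiral (E)‑geranylacetone in one squalene–hopene‑cyclase step that sets both stereocentres.
5. Ring order: the cyclohexane and a sacrificial dihydropyran close together in the enzymatic step, and the dihydropyran is then cut open. The chromenone and catechol rings arrive intact with luteolin.

Assumption: the side chain is read as (1S,2S) (OH trans to the CH2‑aryl arm), (E)‑geranylacetone is bought as the pure E isomer, and the cyclase is used as a recombinant E. coli whole‑cell catalyst.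

**Step 1**
Reactants: 1 (E)‑geranylacetone [(5E)‑6,10‑dimethylundeca‑5,9‑dien‑2‑one]
Product: 2 (4aS,8aS)‑2,5,5,8a‑tetramethyl‑4a,5,6,7,8,8a‑hexahydro‑4H‑chromene (trans‑fused bicyclic enol ether)
Conditions: squalene–hopene cyclase (class II terpene cyclase, EC 5.4.99.17; Alicyclobacillus acidocaldarius enzyme, active‑site variant selected for the C13 ketone, E. coli whole cells), citrate buffer pH 6.0, 0.2 % SDS, 30 °C, 48 h; MTBE extraction
Reagents that add atoms: none
Why: In this enzymatic Brønsted‑acid head‑to‑tail cation–olefin cyclisation the active‑site aspartate protonates the terminal isopropylidene of the chair‑folded E‑olefin, anti addition closes the cyclohexane, the ketone oxygen traps the tertiary cation equatorially and proton loss gives the trans‑fused enol ether, so both stereocentres (4aS,8aS, the sense of hopene ring A) are set at once by asymmetric biocatalysis from an achiral substrate.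

**Step 2**
Reactants: 2 (4aS,8aS)‑2,5,5,8a‑tetramethyl‑4a,5,6,7,8,8a‑hexahydro‑4H‑chromene
Product: 4 (1S,2S)‑1,3,3‑trimethyl‑2‑(2‑oxoethyl)cyclohexyl acetate, via methoxy hydroperoxide 3 (not isolated)
Conditions: O3, CH2Cl2/MeOH 4:1, −78 °C; then Me2S, −78 °C → rt
Reagents that add atoms: ozone, [O-][O+]=O
Why: Ozonolysis (Criegee cleavage with methanol trapping and reductive quench) of the only C=C turns the oxygen‑bearing olefin carbon into the acetate that now protects the tertiary alcohol and the other carbon into the aldehyde, without touching either stereocentre.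

**Step 3**
Reactants: 4 (1S,2S)‑1,3,3‑trimethyl‑2‑(2‑oxoethyl)cyclohexyl acetate
Product: 5 2‑[(1S,2S)‑2‑acetoxy‑2,6,6‑trimethylcyclohexyl]acetic acid
Conditions: NaClO2, NaH2PO4, 2‑methylbut‑2‑ene, t‑BuOH/H2O, rt
Reagents that add atoms: sodium chlorite, [Na+].[O-]Cl=O
Why: The Pinnick oxidation is selective for the aldehyde at buffered pH, so the tertiary acetate survives and the ring stereocentre, which is β to the carbonyl, cannot epimerise.

**Step 4**
Reactants: 5 2‑[(1S,2S)‑2‑acetoxy‑2,6,6‑trimethylcyclohexyl]acetic acid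
Product: 7 (1S,2S)‑2‑(iodomethyl)‑1,3,3‑trimethylcyclohexyl acetate, via acyl hypoiodite 6 (not isolated)
Conditions: PhI(OAc)2, I2, DCE, tungsten lamp, reflux
Reagents that add atoms: iodine, II
Why: In this Suárez variant of the Hunsdiecker iododecarboxylation the photolysed acyl hypoiodite loses CO2 and the primary radical is capped by iodine, and because the radical sits on the exocyclic CH2 neither ring stereocentre is involved.

**Step 5**
Reactants: 8 luteolin [2‑(3,4‑dihydroxyphenyl)‑5,7‑dihydroxy‑4H‑chromen‑4‑one]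
Product: 9 7‑(benzyloxy)‑2‑[3,4‑bis(benzyloxy)phenyl]‑5‑hydroxy‑4H‑chromen‑4‑one
Conditions: BnBr (3.15 equiv), K2CO3 (3.3 equiv), DMF, rt, 16 h
Reagents that add atoms: benzyl bromide, BrCc1ccccc1
Why: In this Williamson etherification the three free phenols are alkylated at room temperature while the 5‑OH, hydrogen‑bonded to the C4 carbonyl, stays free.

**Step 6**
Reactants: 9 7‑(benzyloxy)‑2‑[3,4‑bis(benzyloxy)phenyl]‑5‑hydroxy‑4H‑chromen‑4‑one
Product: 10 7‑(benzyloxy)‑2‑[3,4‑bis(benzyloxy)phenyl]‑5‑hydroxy‑6‑iodo‑4H‑chromen‑4‑one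
Conditions: NIS (1.05 equiv), DMF, rt, dark
Reagents that add atoms: N‑iodosuccinimide, O=C1CCC(=O)N1I
Why: Electrophilic aromatic iodination of 5‑hydroxy‑7‑alkoxyflavones under neutral conditions goes ortho to the free chelated 5‑OH, that is to C6 rather than C8, and the result is checked by HMBC from the 5‑OH proton to the iodinated carbon.

**Step 7**
Reactants: 10 7‑(benzyloxy)‑2‑[3,4‑bis(benzyloxy)phenyl]‑5‑hydroxy‑6‑iodo‑4H‑chromen‑4‑one
Product: 11 5,7‑bis(benzyloxy)‑2‑[3,4‑bis(benzyloxy)phenyl]‑6‑iodo‑4H‑chromen‑4‑one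
Conditions: BnBr, K2CO3, DMF, 70 °C
Reagents that add atoms: benzyl bromide, BrCc1ccccc1
Why: A Williamson etherification under forcing conditions caps the chelated 5‑OH, which removes the only acidic proton before the organozinc step and locks O‑5 so the pyrone can never re‑close to the 8‑substituted isomer.

**Step 8**
Reactants: 7 (1S,2S)‑2‑(iodomethyl)‑1,3,3‑trimethylcyclohexyl acetate; 11 5,7‑bis(benzyloxy)‑2‑[3,4‑bis(benzyloxy)phenyl]‑6‑iodo‑4H‑chromen‑4‑one
Product: 13 (1S,2S)‑2‑({5,7‑bis(benzyloxy)‑2‑[3,4‑bis(benzyloxy)phenyl]‑4‑oxo‑4H‑chromen‑6‑yl}methyl)‑1,3,3‑trimethylcyclohexyl acetate, via alkylzinc iodide 12 (not isolated)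
Conditions: 7 (1.3 equiv), Zn dust (activated with BrCH2CH2Br/TMSCl), LiCl, THF, 45 °C; then 11, Pd(OAc)2 (5 mol %), SPhos (10 mol %), THF/NMP, 55 °C
Reagents that add atoms: none
Why: Direct zinc insertion gives an ester‑tolerant primary alkylzinc, and Negishi cross‑coupling with a bulky biarylphosphine (fast reductive elimination, accepts 2,6‑dialkoxyaryl iodides, ignores pyrone and acetate) forges the C6–CH2 bond at the oxidation level of the target, with the metal on the exocyclic CH2 so no stereocentre is touched.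

**Step 9**
Reactants: 13 (1S,2S)‑2‑({5,7‑bis(benzyloxy)‑2‑[3,4‑bis(benzyloxy)phenyl]‑4‑oxo‑4H‑chromen‑6‑yl}methyl)‑1,3,3‑trimethylcyclohexyl acetate
Product: 14 5,7‑bis(benzyloxy)‑2‑[3,4‑bis(benzyloxy)phenyl]‑6‑{[(1S,2S)‑2‑hydroxy‑2,6,6‑trimethylcyclohexyl]methyl}‑4H‑chromen‑4‑one
Conditions: KOH (2 M), MeOH/THF 1:1, 45 °C, 12 h; then 1 M HCl to pH 6
Reagents that add atoms: none
Why: BAc2 saponification cleaves the acyl–oxygen bond so the tertiary C–O stereocentre is retained, the benzyl ethers are inert, and with O‑5 benzylated even a transient opening of the pyrone can only re‑close to the same 6‑substituted flavone.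

**Step 10**
Reactants: 14 5,7‑bis(benzyloxy)‑2‑[3,4‑bis(benzyloxy)phenyl]‑6‑{[(1S,2S)‑2‑hydroxy‑2,6,6‑trimethylcyclohexyl]methyl}‑4H‑chromen‑4‑one
Product: 15 2‑(3,4‑dihydroxyphenyl)‑5,7‑dihydroxy‑6‑{[(1S,2S)‑2‑hydroxy‑2,6,6‑trimethylcyclohexyl]methyl}‑4H‑chromen‑4‑one (target)
Conditions: H2 (1 atm), 10 % Pd/C, THF/MeOH 1:1, rt, stopped after uptake of 4 equiv
Reagents that add atoms: none
Why: Neutral catalytic hydrogenolysis removes all four benzyl ethers without acid, so the tertiary alcohol can neither dehydrate nor cyclise onto the flanking phenols, and the flavone C2=C3 bond survives at 1 atm and room temperature.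

**Compound list**
1 | (E)‑geranylacetone | CC(=O)CC/C=C(\C)CCC=C(C)C | starting material
2 | (4aS,8aS)‑2,5,5,8a‑tetramethyl‑4a,5,6,7,8,8a‑hexahydro‑4H‑chromene | CC1(C)CCC[C@](C)(OC(C)=C2)[C@H]1C2 | intermediate
3 | (1S,2S)‑2‑(2‑hydroperoxy‑2‑methoxyethyl)‑1,3,3‑trimethylcyclohexyl acetate (epimers at the peroxy carbon, not isolated) | CC1(C)CCC[C@](C)(OC(C)=O)[C@H]1CC(OC)OO | intermediate
4 | (1S,2S)‑1,3,3‑trimethyl‑2‑(2‑oxoethyl)cyclohexyl acetate | CC1(C)CCC[C@](C)(OC(C)=O)[C@H]1CC=O | intermediate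
5 | 2‑[(1S,2S)‑2‑acetoxy‑2,6,6‑trimethylcyclohexyl]acetic acid | CC1(C)CCC[C@](C)(OC(C)=O)[C@H]1CC(=O)O | intermediate
6 | 2‑[(1S,2S)‑2‑acetoxy‑2,6,6‑trimethylcyclohexyl]acetyl hypoiodite (not isolated) | CC1(C)CCC[C@](C)(OC(C)=O)[C@H]1CC(=O)OI | intermediate
7 | (1S,2S)‑2‑(iodomethyl)‑1,3,3‑trimethylcyclohexyl acetate | CC1(C)CCC[C@](C)(OC(C)=O)[C@H]1CI | intermediate
8 | luteolin | O=c1cc(-c2ccc(O)c(O)c2)oc2cc(O)cc(O)c12 | starting material
9 | 7‑(benzyloxy)‑2‑[3,4‑bis(benzyloxy)phenyl]‑5‑hydroxy‑4H‑chromen‑4‑one | O=c1cc(-c2ccc(OCc3ccccc3)c(OCc3ccccc3)c2)oc2cc(OCc3ccccc3)cc(O)c12 | intermediate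
10 | 7‑(benzyloxy)‑2‑[3,4‑bis(benzyloxy)phenyl]‑5‑hydroxy‑6‑iodo‑4H‑chromen‑4‑one | O=c1cc(-c2ccc(OCc3ccccc3)c(OCc3ccccc3)c2)oc2cc(OCc3ccccc3)c(I)c(O)c12 | intermediate
11 | 5,7‑bis(benzyloxy)‑2‑[3,4‑bis(benzyloxy)phenyl]‑6‑iodo‑4H‑chromen‑4‑one | O=c1cc(-c2ccc(OCc3ccccc3)c(OCc3ccccc3)c2)oc2cc(OCc3ccccc3)c(I)c(OCc3ccccc3)c12 | intermediate
12 | {[(1S,2S)‑2‑acetoxy‑2,6,6‑trimethylcyclohexyl]methyl}zinc iodide (not isolated) | CC1(C)CCC[C@](C)(OC(C)=O)[C@H]1C[Zn]I | intermediate
13 | (1S,2S)‑2‑({5,7‑bis(benzyloxy)‑2‑[3,4‑bis(benzyloxy)phenyl]‑4‑oxo‑4H‑chromen‑6‑yl}methyl)‑1,3,3‑trimethylcyclohexyl acetate | CC1(C)CCC[C@](C)(OC(C)=O)[C@H]1Cc1c(OCc2ccccc2)cc2oc(-c3ccc(OCc4ccccc4)c(OCc4ccccc4)c3)cc(=O)c2c1OCc1ccccc1 | intermediate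
14 | 5,7‑bis(benzyloxy)‑2‑[3,4‑bis(benzyloxy)phenyl]‑6‑{[(1S,2S)‑2‑hydroxy‑2,6,6‑trimethylcyclohexyl]methyl}‑4H‑chromen‑4‑one | CC1(C)CCC[C@](C)(O)[C@H]1Cc1c(OCc2ccccc2)cc2oc(-c3ccc(OCc4ccccc4)c(OCc4ccccc4)c3)cc(=O)c2c1OCc1ccccc1 | intermediate
15 | 2‑(3,4‑dihydroxyphenyl)‑5,7‑dihydroxy‑6‑{[(1S,2S)‑2‑hydroxy‑2,6,6‑trimethylcyclohexyl]methyl}‑4H‑chromen‑4‑one | CC1(C)CCC[C@](C)(O)[C@H]1Cc1c(O)cc2oc(-c3ccc(O)c(O)c3)cc(=O)c2c1O | target

**Totals**
Total step count: 10. Longest linear sequence: 7 (steps 1, 2, 3, 4, 8, 9, 10).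

**Three steps most likely to fail**

Step 1 (enzymatic cyclisation). The risks are low turnover, partition of the cation between oxygen capture and deprotonation, and hydrolysis of the enol ether during the long aqueous incubation.
- The fallback sets out from 1 and comes back at 2. It lets the enzyme make only the C–C bond and installs the oxygen chemically.
- A cyclase variant tuned for proton loss converts 1 into (S)‑γ‑dihydroionone F1.
- Buffered mCPBA at 0 °C attacks the exocyclic methylene from the equatorial side, away from the axial methyl of the gem‑dimethyl group. This gives the spiro‑epoxide 4‑[(3S,4S)‑5,5‑dimethyl‑1‑oxaspiro[2.5]octan‑4‑yl]butan‑2‑one F2.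
- LiAlH4 opens the epoxide at its CH2 and reduces the ketone to 4‑[(1S,2S)‑2‑hydroxy‑2,6,6‑trimethylcyclohexyl]butan‑2‑ol F3.
- Dess–Martin periodinane oxidises the secondary alcohol to 4‑[(1S,2S)‑2‑hydroxy‑2,6,6‑trimethylcyclohexyl]butan‑2‑one F4.
- Catalytic PPTS in toluene over molecular sieves closes and dehydrates the ketol to 2. This last operation also recovers any 2 that was hydrolysed during step 1.

Step 8 (Negishi coupling). The risks are slow transmetalation onto an aryl‑palladium flanked by two benzyloxy groups, followed by β‑hydride elimination and hydrodeiodination.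
- The fallback sets out from 5 and comes back at 13. It replaces the in‑situ zinc reagent with an isolable boron nucleophile made without the iodide.
- Acid 5 is esterified with N‑hydroxyphthalimide (DIC, cat. DMAP) to the redox‑active ester 1,3‑dioxoisoindolin‑2‑yl 2‑[(1S,2S)‑2‑acetoxy‑2,6,6‑trimethylcyclohexyl]acetate F5.
- Photochemical decarboxylative borylation (B2cat2, DMAc, blue LEDs, then pinacol/Et3N) gives (1S,2S)‑1,3,3‑trimethyl‑2‑[(4,4,5,5‑tetramethyl‑1,3,2‑dioxaborolan‑2‑yl)methyl]cyclohexyl acetate F6.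
- KHF2 in aqueous methanol gives the crystalline potassium {[(1S,2S)‑2‑acetoxy‑2,6,6‑trimethylcyclohexyl]methyl}trifluoroborate F7.
- F7 is purified and then joined to 11 by Suzuki–Miyaura coupling (Pd(OAc)2/RuPhos, K2CO3, toluene/H2O, 85 °C) to give 13.

Step 9 (cleavage of the hindered tertiary acetate beside the pyrone). The risk is that the base strength and time needed may open or degrade the O‑alkylated flavone.
- The fallback sets out from 13 and comes back at 15. It reverses the order of the two deprotections.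
- Hydrogenolysis of 13 (H2, Pd/C, THF/MeOH) gives (1S,2S)‑2‑{[2‑(3,4‑dihydroxyphenyl)‑5,7‑dihydroxy‑4‑oxo‑4H‑chromen‑6‑yl]methyl}‑1,3,3‑trimethylcyclohexyl acetate F8.
- In degassed 1 M NaOH/MeOH under argon F8 exists as a polyphenolate, whose pyrone is no longer electrophilic. The acetate can therefore be saponified for as long as needed before careful acidification to 15.

**Further compounds**
F1 | step 1 | 4‑[(1S)‑2,2‑dimethyl‑6‑methylidenecyclohexyl]butan‑2‑one, (S)‑γ‑dihydroionone | CC1(C)CCCC(=C)[C@H]1CCC(C)=O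
F2 | step 1 | 4‑[(3S,4S)‑5,5‑dimethyl‑1‑oxaspiro[2.5]octan‑4‑yl]butan‑2‑one | CC1(C)CCC[C@]2(OC2)[C@H]1CCC(C)=O
F3 | step 1 | 4‑[(1S,2S)‑2‑hydroxy‑2,6,6‑trimethylcyclohexyl]butan‑2‑ol (carbinol epimers) | CC1(C)CCC[C@](C)(O)[C@H]1CCC(C)O
F4 | step 1 | 4‑[(1S,2S)‑2‑hydroxy‑2,6,6‑trimethylcyclohexyl]butan‑2‑one | CC1(C)CCC[C@](C)(O)[C@H]1CCC(C)=O
F5 | step 8 | 1,3‑dioxoisoindolin‑2‑yl 2‑[(1S,2S)‑2‑acetoxy‑2,6,6‑trimethylcyclohexyl]acetate | CC1(C)CCC[C@](C)(OC(C)=O)[C@H]1CC(=O)ON1C(=O)c2ccccc2C1=O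
F6 | step 8 | (1S,2S)‑1,3,3‑trimethyl‑2‑[(4,4,5,5‑tetramethyl‑1,3,2‑dioxaborolan‑2‑yl)methyl]cyclohexyl acetate | CC1(C)CCC[C@](C)(OC(C)=O)[C@H]1CB1OC(C)(C)C(C)(C)O1
F7 | step 8 | potassium {[(1S,2S)‑2‑acetoxy‑2,6,6‑trimethylcyclohexyl]methyl}trifluoroborate | CC1(C)CCC[C@](C)(OC(C)=O)[C@H]1C[B-](F)(F)F.[K+]
F8 | step 9 | (1S,2S)‑2‑{[2‑(3,4‑dihydroxyphenyl)‑5,7‑dihydroxy‑4‑oxo‑4H‑chromen‑6‑yl]methyl}‑1,3,3‑trimethylcyclohexyl acetate | CC1(C)CCC[C@](C)(OC(C)=O)[C@H]1Cc1c(O)cc2oc(-c3ccc(O)c(O)c3)cc(=O)c2c1O
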